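**Retrosynthetic overview**
1. The only stereocentre, C3 (R), is set in the last step by an NADPH-dependent isoflavone reductase acting on the free isoflavone 24 (the biosynthetic reduction), so no protecting-group chemistry follows the epimerisable α-aryl ketone.
2. Isoflavone 24 comes from the 4-siloxy-2H-chromene 21 by hydride abstraction at C2 and desilylation.
3. Key disconnection: ring C of 21 is opened at C2–C3 and at C4–C4a, giving the aryloxymethyl cation from chloromethyl ether 6 (a 2-oxonia-diene, C4a=C8a–O1(+)=C2H2) and the siloxy alkyne 18 (C3≡C4–OSi), joined in a cationic formal [4+2] annulation.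
4. Enabling feature: in ring A the ether oxygen O1 carries the formaldehyde-level carbon C2 (an O-aryl oxocarbenium carbon), and C4a, ortho/para to three oxygens of the phloroglucinol-type ring, is a strong Friedel–Crafts nucleophile. Phenol 4 is mirror-symmetric, so both ortho carbons are C4a and no 6-methyl/8-methyl regioisomers can arise. C3–C4 is an arylacetic (ketene-level) unit, nucleophilic at C3 and electrophilic at C4.
5. Ring order: rings A and B are bought as resorcinols (the geranyl chain is put on ring B early by arylcopper substitution); ring C is the only ring formed, in the key step.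

Key step: step 10

Assumption (remark on the chemistry): an NADPH-dependent isoflavone reductase (wild type or a variant found by screening) is taken to accept the 6-methyl and 5'-geranyl groups of 24 and to reduce it in the (3R) sense that is general for this enzyme class.

**Step 1**
Reactants: 1 2-methylresorcinol
Product: 2 1,3-bis(tert-butyldimethylsilyloxy)-2-methylbenzene
Conditions: t-BuMe2SiCl (2.3 equiv), imidazole, DMF, rt
Reagents that add atoms: tert-butyldimethylsilyl chloride, CC(C)(C)[Si](C)(C)Cl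
Why: Imidazole-promoted O-silylation of both phenols of a symmetric diol, so no selectivity question arises.

**Step 2**
Reactants: 2 1,3-bis(tert-butyldimethylsilyloxy)-2-methylbenzene
Product: 4 3,5-bis(tert-butyldimethylsilyloxy)-4-methylphenol, via aryl pinacol boronate 3 (not isolated)
Conditions: [Ir(OMe)(C8H12)]2 (cat.), 4,4'-di-tert-butyl-2,2'-bipyridine (cat.), B2pin2 (1.0 equiv), THF, 80 °C; then H2O2 (30% aq), NaHCO3, THF/H2O, 0 °C
Reagents that add atoms: bis(pinacolato)diboron, CC1(C)OB(OC1(C)C)B1OC(C)(C)C(C)(C)O1 (boron and pinacolate of 3 only); hydrogen peroxide, OO (the phenol oxygen of 4)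
Why: Sterically controlled iridium-catalysed aromatic C–H borylation should occur only at the C–H para to the methyl group (the one position without an ortho substituent), and ipso-oxidation of the C–B bond then gives the phenol.

**Step 3**
Reactants: 4 3,5-bis(tert-butyldimethylsilyloxy)-4-methylphenol
Product: 5 1,3-bis(tert-butyldimethylsilyloxy)-2-methyl-5-[(methylsulfanyl)methoxy]benzene
Conditions: NaH, THF, 0 °C; ClCH2SMe, NaI (cat.), 0 °C to rt
Reagents that add atoms: chloromethyl methyl sulfide, CSCCl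
Why: Williamson etherification of the phenoxide with the activated α-chloro sulfide installs the future C2 as an O,S-acetal carbon.

**Step 4**
Reactants: 5 1,3-bis(tert-butyldimethylsilyloxy)-2-methyl-5-[(methylsulfanyl)methoxy]benzene
Product: 6 1,3-bis(tert-butyldimethylsilyloxy)-5-(chloromethoxy)-2-methylbenzene
Conditions: SO2Cl2 (1.0 equiv), cyclohexene (2 equiv), CH2Cl2, −78 to 0 °C; concentrated and used crude at once
Reagents that add atoms: sulfuryl chloride, O=S(=O)(Cl)Cl
Why: S-chlorination of the O,S-acetal and Pummerer-type fragmentation of the chlorosulfonium salt should give the α-chloro ether, the sulfenyl chloride being trapped by cyclohexene before it can attack the electron-rich ring.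

**Step 5**
Reactants: 7 4,6-dibromoresorcinol
Product: 8 1,5-dibromo-2,4-bis(triisopropylsilyloxy)benzene
Conditions: i-Pr3SiOSO2CF3 (2.3 equiv), 2,6-lutidine, CH2Cl2, 0 °C to rt
Reagents that add atoms: triisopropylsilyl trifluoromethanesulfonate, CC(C)[Si](OS(=O)(=O)C(F)(F)F)(C(C)C)C(C)C
Why: O-silylation with the silyl triflate overcomes the ortho-bromo hindrance; the bulky, weakly basic triisopropylsilyl ethers are chosen because they resist the O-to-C silyl shift in the aryllithiums of steps 6 and 7 and do not intercept the ketenium ion of step 10.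

**Step 6**
Reactants: 8 1,5-dibromo-2,4-bis(triisopropylsilyloxy)benzene; 9 geranyl bromide, (2E)-1-bromo-3,7-dimethylocta-2,6-diene
Product: 12 1-bromo-5-[(2E)-3,7-dimethylocta-2,6-dien-1-yl]-2,4-bis(triisopropylsilyloxy)benzene, via aryllithium 10 (not isolated), via arylcopper 11 (not isolated)
Conditions: n-BuLi (1.0 equiv), THF, −78 °C; CuBr·SMe2 (1.0 equiv), −78 to −40 °C; then 9, −40 to 0 °C
Reagents that add atoms: n-butyllithium, [Li]CCCC (lithium of 10 only); copper bromide dimethyl sulfide complex, [Cu]Br.CSC (copper of 11 only)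
Why: Mono bromine–lithium exchange (a second exchange on the aryl anion is slow), transmetalation to copper and SN2-selective allylic substitution at the primary carbon of geranyl bromide should give the linear product with the (E)-alkene untouched.

**Step 7**
Reactants: 12 1-bromo-5-[(2E)-3,7-dimethylocta-2,6-dien-1-yl]-2,4-bis(triisopropylsilyloxy)benzene
Product: 14 5-[(2E)-3,7-dimethylocta-2,6-dien-1-yl]-2,4-bis(triisopropylsilyloxy)benzaldehyde, via aryllithium 13 (not isolated)
Conditions: n-BuLi (1.05 equiv), THF, −78 °C; DMF (3 equiv), −78 to 0 °C; H2O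
Reagents that add atoms: n-butyllithium, [Li]CCCC (lithium of 13 only); N,N-dimethylformamide, CN(C)C=O (the formyl group of 14)
Why: Bromine–lithium exchange and Bouveault formylation with DMF at −78 °C, below the temperature at which the aryllithium deprotonates the benzylic–allylic CH2 or suffers silyl migration.

**Step 8**
Reactants: 14 5-[(2E)-3,7-dimethylocta-2,6-dien-1-yl]-2,4-bis(triisopropylsilyloxy)benzaldehyde
Product: 15 1-ethynyl-5-[(2E)-3,7-dimethylocta-2,6-dien-1-yl]-2,4-bis(triisopropylsilyloxy)benzene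
Conditions: Me3SiCHN2 (1.2 equiv), LiN(iPr)2 (1.2 equiv), THF, −78 to 0 °C
Reagents that add atoms: trimethylsilyldiazomethane, C[Si](C)(C)C=[N+]=[N-] (the terminal alkyne carbon)
Why: Colvin rearrangement: Peterson-type addition–elimination of lithiated trimethylsilyldiazomethane, loss of N2 and a 1,2-hydride shift give the terminal alkyne under aprotic conditions that spare the aryl silyl ethers.

**Step 9**
Reactants: 15 1-ethynyl-5-[(2E)-3,7-dimethylocta-2,6-dien-1-yl]-2,4-bis(triisopropylsilyloxy)benzene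
Product: 18 triisopropyl({[5-[(2E)-3,7-dimethylocta-2,6-dien-1-yl]-2,4-bis(triisopropylsilyloxy)phenyl]ethynyl}oxy)silane, via lithium acetylide 16 (not isolated), via lithium ynolate 17 (not isolated)
Conditions: LiN(SiMe3)2 (1.1 equiv), THF, −78 °C; t-BuOOLi (from t-BuOOH and LiN(SiMe3)2, 1.1 equiv), −78 to 0 °C; then i-Pr3SiOSO2CF3, −78 °C
Reagents that add atoms: lithium bis(trimethylsilyl)amide, [Li]N([Si](C)(C)C)[Si](C)(C)C (lithium of 16 and 17 only); tert-butyl hydroperoxide, CC(C)(C)OO (the ynol oxygen); triisopropylsilyl trifluoromethanesulfonate, CC(C)[Si](OS(=O)(=O)C(F)(F)F)(C(C)C)C(C)C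
Why: Electrophilic oxygenation of the lithium acetylide by lithium tert-butyl peroxide gives the ynolate, which the hard silyl triflate traps on oxygen to give the isolable triisopropylsilyl ynol ether.

**Step 10**
Reactants: 6 1,3-bis(tert-butyldimethylsilyloxy)-5-(chloromethoxy)-2-methylbenzene; 18 triisopropyl({[5-[(2E)-3,7-dimethylocta-2,6-dien-1-yl]-2,4-bis(triisopropylsilyloxy)phenyl]ethynyl}oxy)silane
Product: 21 5,7-bis(tert-butyldimethylsilyloxy)-3-[5-[(2E)-3,7-dimethylocta-2,6-dien-1-yl]-2,4-bis(triisopropylsilyloxy)phenyl]-6-methyl-4-(triisopropylsilyloxy)-2H-chromene, via aryloxymethyl cation 19 (not isolated), via silyl ketenium ion 20 (not isolated)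
Conditions: 6 (1.3 equiv), 18 (1.0 equiv), 2,6-di-tert-butyl-4-methylpyridine (1.5 equiv), 4 Å molecular sieves, CH2Cl2, −78 °C; AgN(SO2CF3)2 (1.3 equiv) added last, −78 to −40 °C; Et3N quench
Reagents that add atoms: silver bis(trifluoromethanesulfonyl)imide, [Ag+].FC(F)(F)S(=O)(=O)[N-]S(=O)(=O)C(F)(F)F (counter-ion of 19 and 20 only; no atoms in 21)
Why: Proposed new method: silver abstracts chloride from 6 to give the aryloxymethyl cation 19 (the 2-oxonia-diene C4a=C8a–O1(+)=C2), whose CH2 terminus is attacked by the oxygen-activated β-carbon of siloxy alkyne 18 (C2–C3 bond) to give silyl ketenium ion 20, and the digonal ketenium carbon C4 is then trapped by the ortho carbon of ring A (C4–C4a bond) before the base removes the proton, a stepwise cationic formal [4+2] annulation of the oxa-Povarov type. The closest known reactions are the addition of acetal-derived oxocarbenium ions to siloxy alkynes, which gives silyl ketenium ions, and the acid-promoted siloxy-alkyne/arene carbocyclisation that closes tetralone enol ethers through the same kind of ketenium ion. Ring C closes in a 6-exo-dig Friedel–Crafts mode, the attacked C=O(+) π bond lying in the plane of the C3 substituents and exocyclic to the new ring. No stereocentre is created, since C3 and C4 emerge as a tetrasubstituted enol ether and C3 is set in step 13. The step needs capture of 19 by the alkyne rather than by the arenes or the geranyl alkenes (secured by the far higher nucleophilicity of the ynol ether), β-regioselective attack (polarisation by the siloxy oxygen), and closure on ring A rather than attack of O2' on C4 or loss of the silyl group (secured by the bulky, weakly basic triisopropylsilyl groups and the non-coordinating counter-ion), while the mirror symmetry of the aryl ether makes the two ortho carbons identical so that only one regioisomer can form. The hindered pyridine takes up the HN(SO2CF3)2 released, so that the enol ether, the aryl silyl ethers and the geranyl chain should survive.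

**Step 11**
Reactants: 21 5,7-bis(tert-butyldimethylsilyloxy)-3-[5-[(2E)-3,7-dimethylocta-2,6-dien-1-yl]-2,4-bis(triisopropylsilyloxy)phenyl]-6-methyl-4-(triisopropylsilyloxy)-2H-chromene
Product: 23 5,7-bis(tert-butyldimethylsilyloxy)-3-[5-[(2E)-3,7-dimethylocta-2,6-dien-1-yl]-2,4-bis(triisopropylsilyloxy)phenyl]-6-methyl-4H-chromen-4-one, via 4-siloxybenzopyrylium salt 22 (not isolated)
Conditions: Ph3CBF4 (1.05 equiv), CH2Cl2, −78 to −20 °C; then aq NaHCO3
Reagents that add atoms: trityl tetrafluoroborate, c1ccc(cc1)[C+](c1ccccc1)c1ccccc1.F[B-](F)(F)F (counter-ion of 22 only; no atoms in 23)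
Why: Hydride abstraction from a silyl enol ether by trityl cation (a known enol-ether-to-enone oxidation) should be especially easy here because the C2–H is both α to O1 and allylic and its loss gives the aromatic 4-siloxybenzopyrylium 22, which is desilylated on hydrolytic work-up to the isoflavone.

**Step 12**
Reactants: 23 5,7-bis(tert-butyldimethylsilyloxy)-3-[5-[(2E)-3,7-dimethylocta-2,6-dien-1-yl]-2,4-bis(triisopropylsilyloxy)phenyl]-6-methyl-4H-chromen-4-one
Product: 24 3-[5-[(2E)-3,7-dimethylocta-2,6-dien-1-yl]-2,4-dihydroxyphenyl]-5,7-dihydroxy-6-methyl-4H-chromen-4-one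
Conditions: Bu4NF (6 equiv), AcOH (6 equiv), THF, 0 °C to rt
Reagents that add atoms: none
Why: Fluoride-mediated cleavage of the four aryl silyl ethers, buffered with acetic acid, needs no acid that could cyclise the geranyl chain onto O4' and is done while the molecule has no stereocentre to lose.

**Step 13**
Reactants: 24 3-[5-[(2E)-3,7-dimethylocta-2,6-dien-1-yl]-2,4-dihydroxyphenyl]-5,7-dihydroxy-6-methyl-4H-chromen-4-one
Product: 25 (3R)-3-[5-[(2E)-3,7-dimethylocta-2,6-dien-1-yl]-2,4-dihydroxyphenyl]-5,7-dihydroxy-6-methyl-2,3-dihydro-4H-chromen-4-one (target)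
Conditions: isoflavone reductase (NADPH-dependent 2'-hydroxyisoflavone reductase, EC 1.3.1.45, recombinant), NADP+ (cat.), 2-propanol (5% v/v) with an NADP-dependent alcohol dehydrogenase for cofactor recycling, KH2PO4/K2HPO4 buffer pH 6.5, DMSO (5% v/v), 30 °C, under argon
Reagents that add atoms: none
Why: Enzymatic conjugate reduction by an isoflavone reductase: hydride from NADPH adds to C2 and the enol is protonated at C3 on one face inside the active site, which should give the (3R)-isoflavanone as in the biosynthesis of 2'-hydroxyisoflavanones such as vestitone and dalbergioidin, and the near-neutral buffer should not epimerise C3.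

**Compound list**
1 | 2-methylresorcinol (2-methylbenzene-1,3-diol) | Cc1c(O)cccc1O | starting material
2 | 1,3-bis(tert-butyldimethylsilyloxy)-2-methylbenzene | Cc1c(O[Si](C)(C)C(C)(C)C)cccc1O[Si](C)(C)C(C)(C)C | intermediate
3 | 2-[3,5-bis(tert-butyldimethylsilyloxy)-4-methylphenyl]-4,4,5,5-tetramethyl-1,3,2-dioxaborolane (not isolated) | Cc1c(O[Si](C)(C)C(C)(C)C)cc(B2OC(C)(C)C(C)(C)O2)cc1O[Si](C)(C)C(C)(C)C | intermediate
4 | 3,5-bis(tert-butyldimethylsilyloxy)-4-methylphenol | Cc1c(O[Si](C)(C)C(C)(C)C)cc(O)cc1O[Si](C)(C)C(C)(C)C | intermediate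
5 | 1,3-bis(tert-butyldimethylsilyloxy)-2-methyl-5-[(methylsulfanyl)methoxy]benzene | CSCOc1cc(O[Si](C)(C)C(C)(C)C)c(C)c(O[Si](C)(C)C(C)(C)C)c1 | intermediate
6 | 1,3-bis(tert-butyldimethylsilyloxy)-5-(chloromethoxy)-2-methylbenzene | ClCOc1cc(O[Si](C)(C)C(C)(C)C)c(C)c(O[Si](C)(C)C(C)(C)C)c1 | intermediate
7 | 4,6-dibromoresorcinol (4,6-dibromobenzene-1,3-diol) | Oc1cc(O)c(Br)cc1Br | starting material
8 | 1,5-dibromo-2,4-bis(triisopropylsilyloxy)benzene | CC(C)[Si](Oc1cc(O[Si](C(C)C)(C(C)C)C(C)C)c(Br)cc1Br)(C(C)C)C(C)C | intermediate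
9 | geranyl bromide, (2E)-1-bromo-3,7-dimethylocta-2,6-diene | CC(C)=CCC/C(C)=C/CBr | starting material
10 | [5-bromo-2,4-bis(triisopropylsilyloxy)phenyl]lithium (not isolated) | [Li]c1cc(Br)c(O[Si](C(C)C)(C(C)C)C(C)C)cc1O[Si](C(C)C)(C(C)C)C(C)C | intermediate
11 | [5-bromo-2,4-bis(triisopropylsilyloxy)phenyl]copper (not isolated) | [Cu]c1cc(Br)c(O[Si](C(C)C)(C(C)C)C(C)C)cc1O[Si](C(C)C)(C(C)C)C(C)C | intermediate
12 | 1-bromo-5-[(2E)-3,7-dimethylocta-2,6-dien-1-yl]-2,4-bis(triisopropylsilyloxy)benzene | CC(C)=CCC/C(C)=C/Cc1cc(Br)c(O[Si](C(C)C)(C(C)C)C(C)C)cc1O[Si](C(C)C)(C(C)C)C(C)C | intermediate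
13 | {5-[(2E)-3,7-dimethylocta-2,6-dien-1-yl]-2,4-bis(triisopropylsilyloxy)phenyl}lithium (not isolated) | CC(C)=CCC/C(C)=C/Cc1cc([Li])c(O[Si](C(C)C)(C(C)C)C(C)C)cc1O[Si](C(C)C)(C(C)C)C(C)C | intermediate
14 | 5-[(2E)-3,7-dimethylocta-2,6-dien-1-yl]-2,4-bis(triisopropylsilyloxy)benzaldehyde | CC(C)=CCC/C(C)=C/Cc1cc(C=O)c(O[Si](C(C)C)(C(C)C)C(C)C)cc1O[Si](C(C)C)(C(C)C)C(C)C | intermediate
15 | 1-ethynyl-5-[(2E)-3,7-dimethylocta-2,6-dien-1-yl]-2,4-bis(triisopropylsilyloxy)benzene | CC(C)=CCC/C(C)=C/Cc1cc(C#C)c(O[Si](C(C)C)(C(C)C)C(C)C)cc1O[Si](C(C)C)(C(C)C)C(C)C | intermediate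
16 | lithium acetylide of 15 (not isolated) | CC(C)=CCC/C(C)=C/Cc1cc(C#C[Li])c(O[Si](C(C)C)(C(C)C)C(C)C)cc1O[Si](C(C)C)(C(C)C)C(C)C | intermediate
17 | lithium 2-{5-[(2E)-3,7-dimethylocta-2,6-dien-1-yl]-2,4-bis(triisopropylsilyloxy)phenyl}ethynolate (not isolated) | [Li+].CC(C)=CCC/C(C)=C/Cc1cc(C#C[O-])c(O[Si](C(C)C)(C(C)C)C(C)C)cc1O[Si](C(C)C)(C(C)C)C(C)C | intermediate
18 | triisopropyl({[5-[(2E)-3,7-dimethylocta-2,6-dien-1-yl]-2,4-bis(triisopropylsilyloxy)phenyl]ethynyl}oxy)silane | CC(C)=CCC/C(C)=C/Cc1cc(C#CO[Si](C(C)C)(C(C)C)C(C)C)c(O[Si](C(C)C)(C(C)C)C(C)C)cc1O[Si](C(C)C)(C(C)C)C(C)C | intermediate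
19 | [3,5-bis(tert-butyldimethylsilyloxy)-4-methylphenyl](methylidene)oxonium bis(trifluoromethanesulfonyl)imide (not isolated) | C=[O+]c1cc(O[Si](C)(C)C(C)(C)C)c(C)c(O[Si](C)(C)C(C)(C)C)c1.FC(F)(F)S(=O)(=O)[N-]S(=O)(=O)C(F)(F)F | intermediate
20 | O-triisopropylsilyl ketenium bis(trifluoromethanesulfonyl)imide carrying the ring-B aryl group and the aryloxymethyl group on the ketene carbon (not isolated) | CC(C)=CCC/C(C)=C/Cc1cc(C(COc2cc(O[Si](C)(C)C(C)(C)C)c(C)c(O[Si](C)(C)C(C)(C)C)c2)=C=[O+][Si](C(C)C)(C(C)C)C(C)C)c(O[Si](C(C)C)(C(C)C)C(C)C)cc1O[Si](C(C)C)(C(C)C)C(C)C.FC(F)(F)S(=O)(=O)[N-]S(=O)(=O)C(F)(F)F | intermediate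
21 | 5,7-bis(tert-butyldimethylsilyloxy)-3-[5-[(2E)-3,7-dimethylocta-2,6-dien-1-yl]-2,4-bis(triisopropylsilyloxy)phenyl]-6-methyl-4-(triisopropylsilyloxy)-2H-chromene | CC(C)=CCC/C(C)=C/Cc1cc(C2=C(O[Si](C(C)C)(C(C)C)C(C)C)c3c(O[Si](C)(C)C(C)(C)C)c(C)c(O[Si](C)(C)C(C)(C)C)cc3OC2)c(O[Si](C(C)C)(C(C)C)C(C)C)cc1O[Si](C(C)C)(C(C)C)C(C)C | intermediate
22 | 5,7-bis(tert-butyldimethylsilyloxy)-3-[5-[(2E)-3,7-dimethylocta-2,6-dien-1-yl]-2,4-bis(triisopropylsilyloxy)phenyl]-6-methyl-4-(triisopropylsilyloxy)chromenylium tetrafluoroborate (not isolated) | CC(C)=CCC/C(C)=C/Cc1cc(-c2c[o+]c3cc(O[Si](C)(C)C(C)(C)C)c(C)c(O[Si](C)(C)C(C)(C)C)c3c2O[Si](C(C)C)(C(C)C)C(C)C)c(O[Si](C(C)C)(C(C)C)C(C)C)cc1O[Si](C(C)C)(C(C)C)C(C)C.F[B-](F)(F)F | intermediate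
23 | 5,7-bis(tert-butyldimethylsilyloxy)-3-[5-[(2E)-3,7-dimethylocta-2,6-dien-1-yl]-2,4-bis(triisopropylsilyloxy)phenyl]-6-methyl-4H-chromen-4-one | CC(C)=CCC/C(C)=C/Cc1cc(-c2coc3cc(O[Si](C)(C)C(C)(C)C)c(C)c(O[Si](C)(C)C(C)(C)C)c3c2=O)c(O[Si](C(C)C)(C(C)C)C(C)C)cc1O[Si](C(C)C)(C(C)C)C(C)C | intermediate
24 | 3-[5-[(2E)-3,7-dimethylocta-2,6-dien-1-yl]-2,4-dihydroxyphenyl]-5,7-dihydroxy-6-methyl-4H-chromen-4-one | CC(C)=CCC/C(C)=C/Cc1cc(-c2coc3cc(O)c(C)c(O)c3c2=O)c(O)cc1O | intermediate
25 | (3R)-3-[5-[(2E)-3,7-dimethylocta-2,6-dien-1-yl]-2,4-dihydroxyphenyl]-5,7-dihydroxy-6-methyl-2,3-dihydro-4H-chromen-4-one | CC(C)=CCC/C(C)=C/Cc1cc([C@@H]2COc3cc(O)c(C)c(O)c3C2=O)c(O)cc1O | target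

**Step count and risks**
Total step count: 13 steps. Longest linear sequence: 9 steps (7 → 8 → 12 → 14 → 15 → 18 → 21 → 23 → 24 → 25; steps 5 to 13); the ring-A arm (steps 1 to 4) joins at step 10.

Three steps most likely to fail:

1. Step 10 (key step). The aryloxymethyl cation may be consumed by Friedel–Crafts self-condensation of the electron-rich aryl ether or by hydride transfer from C2 of the product. The ketenium ion may lose its silyl group or be captured by O2' instead of C4a. Ring closure may also be slowed by crowding between the silyloxy groups at C4 and C5. The fallback makes the same two bonds separately with known reactions; it sets out from 15 (taken to the ynolate 17 as in step 9) and from 6, and comes back at 21. Quenching 17 with water instead of the silyl triflate should give {5-[(2E)-3,7-dimethylocta-2,6-dien-1-yl]-2,4-bis(triisopropylsilyloxy)phenyl}acetic acid F1. Double deprotonation with LiN(iPr)2 (2.1 equiv, THF, −78 °C) gives the dilithium enediolate F2, which is C-alkylated by 6 to the racemic 3-[3,5-bis(tert-butyldimethylsilyloxy)-4-methylphenoxy]-2-arylpropanoic acid F3 (C2–C3 bond). 1-Chloro-N,N,2-trimethylprop-1-en-1-amine converts it under neutral conditions into the acid chloride F4. AgOSO2CF3 with 2,6-di-tert-butyl-4-methylpyridine (CH2Cl2, −78 °C) should then induce intramolecular Friedel–Crafts acylation of ring A to the racemic tetrasilyl isoflavanone F5 (C4–C4a bond). Soft enolisation with i-Pr3SiOSO2CF3 and Et3N (CH2Cl2, 0 °C) returns to 21.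

2. Step 13. The enzyme may fail to bind or turn over the lipophilic 6-methyl-5'-geranyl substrate, or the substrate may stay out of solution in the buffer. The chemical fallback sets out from 23 and comes back at 25. Asymmetric transfer hydrogenation with RuCl[(R,R)-TsNCH(Ph)CH(Ph)NH2](p-cymene) in HCO2H/Et3N (EtOAc, 40 °C; the antipodal catalyst is used if this one gives the mirror-image alcohol) reduces the C2=C3 bond and then, with dynamic kinetic resolution of the racemising ketone, the carbonyl group. This should give the cis-(3R,4R)-tetrasilyl isoflavan-4-ol F6. Dess–Martin periodinane with NaHCO3 (CH2Cl2, 0 °C) re-oxidises C4 without touching C3 to give the (3R)-tetrasilyl isoflavanone F7. HF·pyridine with extra pyridine in THF at 0 °C (acidic fluoride, no enolate) then removes the four silyl groups to give 25.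

3. Step 4. Electrophilic chlorination or sulfenylation of the very electron-rich ring A may compete with S-chlorination, and the chloromethyl ether may self-condense on concentration. The fallback sets out from 4 and comes back at 6, bypassing 5. The sodium phenoxide of 4 (NaH, THF) is added slowly to a large excess of bromochloromethane at 0 °C to rt, so that displacement of bromide gives 6 directly, with no sulfur or electrophilic chlorine species present and with the excess dihalide suppressing the bis(aryloxy)methane; this fallback makes no new compound (F0).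

**Further compounds**
F1 | step 10 | {5-[(2E)-3,7-dimethylocta-2,6-dien-1-yl]-2,4-bis(triisopropylsilyloxy)phenyl}acetic acid | CC(C)=CCC/C(C)=C/Cc1cc(CC(=O)O)c(O[Si](C(C)C)(C(C)C)C(C)C)cc1O[Si](C(C)C)(C(C)C)C(C)C
F2 | step 10 | dilithium enediolate of F1 | [Li+].[Li+].CC(C)=CCC/C(C)=C/Cc1cc(C=C([O-])[O-])c(O[Si](C(C)C)(C(C)C)C(C)C)cc1O[Si](C(C)C)(C(C)C)C(C)C
F3 | step 10 | racemic 3-[3,5-bis(tert-butyldimethylsilyloxy)-4-methylphenoxy]-2-{5-[(2E)-3,7-dimethylocta-2,6-dien-1-yl]-2,4-bis(triisopropylsilyloxy)phenyl}propanoic acid | CC(C)=CCC/C(C)=C/Cc1cc(C(COc2cc(O[Si](C)(C)C(C)(C)C)c(C)c(O[Si](C)(C)C(C)(C)C)c2)C(=O)O)c(O[Si](C(C)C)(C(C)C)C(C)C)cc1O[Si](C(C)C)(C(C)C)C(C)C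
F4 | step 10 | racemic acid chloride of F3 | CC(C)=CCC/C(C)=C/Cc1cc(C(COc2cc(O[Si](C)(C)C(C)(C)C)c(C)c(O[Si](C)(C)C(C)(C)C)c2)C(Cl)=O)c(O[Si](C(C)C)(C(C)C)C(C)C)cc1O[Si](C(C)C)(C(C)C)C(C)C
F5 | step 10 | racemic 5,7-bis(tert-butyldimethylsilyloxy)-3-{5-[(2E)-3,7-dimethylocta-2,6-dien-1-yl]-2,4-bis(triisopropylsilyloxy)phenyl}-6-methylchroman-4-one | CC(C)=CCC/C(C)=C/Cc1cc(C2COc3cc(O[Si](C)(C)C(C)(C)C)c(C)c(O[Si](C)(C)C(C)(C)C)c3C2=O)c(O[Si](C(C)C)(C(C)C)C(C)C)cc1O[Si](C(C)C)(C(C)C)C(C)C
F6 | step 13 | (3R,4R)-5,7-bis(tert-butyldimethylsilyloxy)-3-{5-[(2E)-3,7-dimethylocta-2,6-dien-1-yl]-2,4-bis(triisopropylsilyloxy)phenyl}-6-methylchroman-4-ol (cis) | CC(C)=CCC/C(C)=C/Cc1cc([C@@H]2COc3cc(O[Si](C)(C)C(C)(C)C)c(C)c(O[Si](C)(C)C(C)(C)C)c3[C@@H]2O)c(O[Si](C(C)C)(C(C)C)C(C)C)cc1O[Si](C(C)C)(C(C)C)C(C)C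
F7 | step 13 | (3R)-5,7-bis(tert-butyldimethylsilyloxy)-3-{5-[(2E)-3,7-dimethylocta-2,6-dien-1-yl]-2,4-bis(triisopropylsilyloxy)phenyl}-6-methylchroman-4-one | CC(C)=CCC/C(C)=C/Cc1cc([C@@H]2COc3cc(O[Si](C)(C)C(C)(C)C)c(C)c(O[Si](C)(C)C(C)(C)C)c3C2=O)c(O[Si](C(C)C)(C(C)C)C(C)C)cc1O[Si](C(C)C)(C(C)C)C(C)C
F0 | step 4 | none | none
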